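## Retrosynthetic overview

1. The C16–OAc bond is made last. A carboxylate-directed allylic C–H acetoxylation puts the acetate on the one methyl that is cis to CO2H in the 6-oxo (13E)-dienoic acid. This turns 13E-CH3 into 13Z-CH2OAc without touching the alkene.
2. The C6 ketone comes from allylic C–H oxidation of the Δ7 alkene of the bicyclic dienoic acid, after ester hydrolysis.
3. Both rings come from one catalytic enantioselective proton-initiated bicyclization of ethyl (2E,6E,10E)-geranylgeranoate. Ring A closes first, ring B second, and C5, C9 and C10 are set together. The conjugated enoate ends the cascade and becomes the side chain.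
4. The tetraene ester comes from (5E,9E)-farnesylacetone and triethyl phosphonoacetate by Horner–Wadsworth–Emmons olefination.

Assumption: all-E farnesylacetone is bought as such (the commercial E/Z mixture would first be fractionated); catalysts are bought or made separately and not counted; labdane numbering is used (C15 carboxyl, C16 methyl on C13, C17 methyl on C8).

## Route

Step 1
Reactants: 1 (5E,9E)-6,10,14-trimethylpentadeca-5,9,13-trien-2-one (farnesylacetone); 2 triethyl phosphonoacetate
Product: 4 ethyl (2E,6E,10E)-3,7,11,15-tetramethylhexadeca-2,6,10,14-tetraenoate (ethyl geranylgeranoate), via sodium phosphonoacetate carbanion 3 (not isolated)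
Conditions: NaH, THF, 0 °C to 50 °C; SiO2 chromatography (2E isomer)
Reagents that add atoms: none
Why: Horner–Wadsworth–Emmons olefination of a methyl ketone, in which reversible addition places the long chain trans to the ester (2E:2Z about 4:1) and the minor 2Z ester is removed on silica; no stereocenter is formed.

Step 2
Reactants: 4 ethyl (2E,6E,10E)-geranylgeranoate
Product: 5 ethyl (5R,9R,10R,13E)-labda-7,13-dien-15-oate (ent-labdane series)
Conditions: mirror-image confined imidodiphosphorimidate Brønsted acid (ent-IDPi, the enantiomer of the catalyst that gives the 10β-methyl series; 5 mol %), (CF3)3COH, −20 °C, 4 d; AgNO3–SiO2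
Reagents that add atoms: none
Why: Proposed new method: the confined chiral acid protonates only the terminal 14,15-alkene, and the chair–chair folded polyene closes ring A and then ring B by anti additions across the two E-alkenes (Stork–Eschenmoser course), which sets C5, C10 and C9 in one event (trans-decalin, C9 chain cis to the C10 methyl) with the absolute sense fixed by the catalyst anion; the conjugated 2,3-alkene is too electron-poor to add, so the tertiary C8 cation ends by loss of H7 to the catalyst anion (any exocyclic isomer is re-protonated to the same cation and funnelled to the Δ7 ester); closest known reaction type: imidodiphosphorimidate-catalysed asymmetric polyene cyclizations of homofarnesol and homofarnesic acid in fluorinated alcohols, which end by O-trapping instead of proton loss.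

Step 3
Reactants: 5 ethyl (5R,9R,10R,13E)-labda-7,13-dien-15-oate
Product: 7 (5R,9R,10R,13E)-labda-7,13-dien-15-oic acid, via potassium carboxylate 6 (not isolated)
Conditions: KOH, EtOH/H2O, 80 °C; then 1 M HCl
Reagents that add atoms: potassium hydroxide, [K+].[OH-]
Why: Ester saponification (BAc2) that leaves both trisubstituted alkenes and the three stereocenters untouched, since none of them is next to an acidifying group.

Step 4
Reactants: 7 (5R,9R,10R,13E)-labda-7,13-dien-15-oic acid
Product: 8 (5R,9R,10S,13E)-6-oxolabda-7,13-dien-15-oic acid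
Conditions: Rh2(cap)4 [dirhodium tetrakis(caprolactamate), 1 mol %], 70% aq. t-BuOOH (5 equiv), ClCH2CH2Cl, 40 °C
Reagents that add atoms: tert-butyl hydroperoxide, CC(C)(C)OO
Why: Dirhodium caprolactamate/t-BuOOH allylic C–H oxidation, in which the tert-butylperoxyl radical abstracts the secondary allylic C6–H of the only electron-rich alkene and oxygen ends at C6 because the other allyl terminus C8 is fully substituted, while the γ-hydrogens of the electron-poor enoic acid are polarity-mismatched; no stereocenter is formed and C5 keeps the trans ring fusion, which is also the thermodynamic one.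

Step 5
Reactants: 8 (5R,9R,10S,13E)-6-oxolabda-7,13-dien-15-oic acid
Product: 9 (5R,9R,10S,13Z)-16-acetoxy-6-oxolabda-7,13-dien-15-oic acid (target)
Conditions: Pd(OAc)2 (10 mol %), 1,2-bis(phenylsulfinyl)ethane (10 mol %), 1,4-benzoquinone (2 equiv), AcOH (10 equiv), 1,4-dioxane, 45 °C
Reagents that add atoms: acetic acid, CC(=O)O
Why: Proposed new method: the substrate carboxylate binds divalent palladium and holds it over the only γ-methyl that is cis to it (C16), acetate-assisted concerted metalation–deprotonation gives a six-membered O,C-chelated allyl-palladium species without rotation about C13–C14, and benzoquinone then drives C–O bond formation between palladium-bound acetate and the unhindered CH2 terminus, which restores the conjugated acid with CH2OAc cis to CO2H (13Z) and releases zerovalent palladium that benzoquinone/AcOH reoxidise; the substrate's own carboxyl lies in the nodal plane of the allyl unit, so closure to the butenolide is stereoelectronically slow (5-endo) while acetate is in excess; closest known reaction types: palladium/bis-sulfoxide allylic C–H acetoxylation of terminal alkenes and carboxylate-directed benzylic C–H lactonization of 2-methylbenzoic acids.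

## Compound list

1 | (5E,9E)-6,10,14-trimethylpentadeca-5,9,13-trien-2-one ((E,E)-farnesylacetone) | CC(=O)CC/C=C(\C)CC/C=C(\C)CCC=C(C)C | starting material
2 | triethyl phosphonoacetate | CCOC(=O)CP(=O)(OCC)OCC | starting material
3 | sodium salt of the triethyl phosphonoacetate carbanion | CCOC(=O)[CH-]P(=O)(OCC)OCC.[Na+] | intermediate
4 | ethyl (2E,6E,10E)-3,7,11,15-tetramethylhexadeca-2,6,10,14-tetraenoate (ethyl geranylgeranoate) | CCOC(=O)/C=C(\C)CC/C=C(\C)CC/C=C(\C)CCC=C(C)C | intermediate
5 | ethyl (5R,9R,10R,13E)-labda-7,13-dien-15-oate (ent-labdane: trans-decalin, C9 side chain cis to the C10 methyl, H-5 and H-9 on the opposite face) | C/C(=C\C(=O)OCC)CC[C@@H]1C(C)=CC[C@@H]2C(C)(C)CCC[C@@]12C | intermediate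
6 | potassium (5R,9R,10R,13E)-labda-7,13-dien-15-oate | C/C(=C\C(=O)[O-])CC[C@@H]1C(C)=CC[C@@H]2C(C)(C)CCC[C@@]12C.[K+] | intermediate
7 | (5R,9R,10R,13E)-labda-7,13-dien-15-oic acid | C/C(=C\C(=O)O)CC[C@@H]1C(C)=CC[C@@H]2C(C)(C)CCC[C@@]12C | intermediate
8 | (5R,9R,10S,13E)-6-oxolabda-7,13-dien-15-oic acid | C/C(=C\C(=O)O)CC[C@@H]1C(C)=CC(=O)[C@@H]2C(C)(C)CCC[C@@]12C | intermediate
9 | (5R,9R,10S,13Z)-16-acetoxy-6-oxolabda-7,13-dien-15-oic acid | CC(=O)OC/C(=C\C(=O)O)CC[C@@H]1C(C)=CC(=O)[C@@H]2C(C)(C)CCC[C@@]12C | target

## Step count and risks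

Total step count: 5. Longest linear sequence: 5 (1 → 4 → 5 → 7 → 8 → 9).

The three steps most likely to fail are step 5, step 2 and step 4, in that order.

The directed acetoxylation (step 5) is new. It may fail to cleave the C–H bond of the conjugated methyl, may close to the butenolide, or may erode the alkene geometry. The fallback uses only known reactions, sets out from 7 and comes back at 9. It fixes the cis relation of C16–O and C15 in a ring instead of by C–H activation.
- Treatment of 7 with LiN(i-Pr)2 (2.5 equiv, THF/HMPA, −78 °C) removes the γ-hydrogen syn to the carboxylate, on C16. Kinetic protonation with AcOH then moves the alkene out of conjugation and gives (5R,9R,10R)-labda-7,13(16)-dien-15-oic acid F1.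
- Phenylselenolactonization (PhSeCl, Et3N, CH2Cl2, −78 °C) gives 13-(phenylselanyl)-(5R,9R,10R)-labd-7-en-15,16-olide F2 (C13 epimers; C15 is the carbonyl, C16 carries the ring oxygen).
- H2O2/pyridine oxidation with syn-elimination of PhSeOH gives the butenolide (5R,9R,10R)-labda-7,13-dien-15,16-olide F3.
- Allylic oxidation as in step 4 gives (5R,9R,10S)-6-oxolabda-7,13-dien-15,16-olide F4.
- NaOH (1.0 equiv, THF/H2O, 0 °C) opens the lactone to sodium (5R,9R,10S,13Z)-16-hydroxy-6-oxolabda-7,13-dien-15-oate F5.
- After freeze-drying, alkylation of the carboxylate with 4-methoxybenzyl chloride (DMF, NaI cat.) gives 4-methoxybenzyl (5R,9R,10S,13Z)-16-hydroxy-6-oxolabda-7,13-dien-15-oate F6.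
- F6 is acetylated at once (Ac2O, pyridine, DMAP, 0 °C) to 4-methoxybenzyl (5R,9R,10S,13Z)-16-acetoxy-6-oxolabda-7,13-dien-15-oate F7.
- CF3CO2H in CH2Cl2 at 0 °C removes the 4-methoxybenzyl ester and gives 9.

The asymmetric bicyclization (step 2) is also new for a polyene that ends by proton loss. It may give low enantiomeric ratio, stop at the monocycle, or give the wrong alkene isomer. The fallback uses known chemistry, sets out from 4 and comes back at 5. Fluorosulfonic acid in 2-nitropropane at −78 °C (Et3N quench) is the established superacid bicyclization of all-E polyprenyl esters. It gives the racemic Δ7 ester, that is 5 together with its mirror image ethyl (5S,9S,10S,13E)-labda-7,13-dien-15-oate F8. Preparative chiral SFC on an amylose carbamate phase separates the two, and 5 continues with step 3. The same column upgrades material of incomplete enantiomeric ratio from step 2.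

The allylic oxidation (step 4) may attack C9–H or the C17 methyl instead of C6. The fallback uses known chemistry, sets out from 7 and comes back at 8. It brings the oxygen in through the alkene instead of by C–H abstraction.
- Hydroxyselenation (PhSeCl, MeCN/H2O, rt) adds selenium to C7 on the face away from the C10 methyl and water to C8 trans-diaxially. It gives (13E)-8-hydroxy-7-(phenylselanyl)-ent-labd-13-en-15-oic acid F9 (SePh trans and 8-OH cis to the C10 methyl), which is not isolated.
- H2O2 oxidation with syn-elimination of PhSeOH (only C6 carries a β-hydrogen) gives the tertiary allylic alcohol (13E)-8-hydroxy-ent-labda-6,13-dien-15-oic acid F10.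
- Pyridinium chlorochromate ([C5H5NH][CrO3Cl], CH2Cl2, rt) then effects the Babler–Dauben oxidative 1,3-transposition to 8.

Further compounds
F1 | step 5 | (5R,9R,10R)-labda-7,13(16)-dien-15-oic acid | C=C(CC(=O)O)CC[C@@H]1C(C)=CC[C@@H]2C(C)(C)CCC[C@@]12C
F2 | step 5 | 13-(phenylselanyl)-(5R,9R,10R)-labd-7-en-15,16-olide (C13 epimers) | O=C1CC(CC[C@@H]2C(C)=CC[C@@H]3C(C)(C)CCC[C@@]23C)([Se]c4ccccc4)CO1
F3 | step 5 | (5R,9R,10R)-labda-7,13-dien-15,16-olide | O=C1C=C(CC[C@@H]2C(C)=CC[C@@H]3C(C)(C)CCC[C@@]23C)CO1
F4 | step 5 | (5R,9R,10S)-6-oxolabda-7,13-dien-15,16-olide | O=C1C=C(CC[C@@H]2C(C)=CC(=O)[C@@H]3C(C)(C)CCC[C@@]23C)CO1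
F5 | step 5 | sodium (5R,9R,10S,13Z)-16-hydroxy-6-oxolabda-7,13-dien-15-oate | OC/C(=C\C(=O)[O-])CC[C@@H]1C(C)=CC(=O)[C@@H]2C(C)(C)CCC[C@@]12C.[Na+]
F6 | step 5 | 4-methoxybenzyl (5R,9R,10S,13Z)-16-hydroxy-6-oxolabda-7,13-dien-15-oate | OC/C(=C\C(=O)OCc3ccc(OC)cc3)CC[C@@H]1C(C)=CC(=O)[C@@H]2C(C)(C)CCC[C@@]12C
F7 | step 5 | 4-methoxybenzyl (5R,9R,10S,13Z)-16-acetoxy-6-oxolabda-7,13-dien-15-oate | CC(=O)OC/C(=C\C(=O)OCc3ccc(OC)cc3)CC[C@@H]1C(C)=CC(=O)[C@@H]2C(C)(C)CCC[C@@]12C
F8 | step 2 | ethyl (5S,9S,10S,13E)-labda-7,13-dien-15-oate | C/C(=C\C(=O)OCC)CC[C@H]1C(C)=CC[C@H]2C(C)(C)CCC[C@]12C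
F9 | step 4 | (13E)-8-hydroxy-7-(phenylselanyl)-ent-labd-13-en-15-oic acid (SePh trans and 8-OH cis to the C10 methyl) | C/C(=C\C(=O)O)CC[C@@H]1[C@](C)(O)[C@@H]([Se]c3ccccc3)C[C@@H]2C(C)(C)CCC[C@@]12C
F10 | step 4 | (13E)-8-hydroxy-ent-labda-6,13-dien-15-oic acid (8-OH cis to the C10 methyl) | C/C(=C\C(=O)O)CC[C@@H]1[C@](C)(O)C=C[C@@H]2C(C)(C)CCC[C@@]12C
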